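## Analysis of the target

The target 14 is a 1,4-naphthoquinone in which ring A is the quinone (C1 to C4 with C4a and C8a), ring B is the fused benzene ring (C4a to C8a) and ring C is a 3,4-dimethoxyphenyl group bound through C1' to C8. Methoxy groups sit on C2 of ring A, on C6 of ring B and on C3' and C4' of ring C. There is no stereocentre, and ring C has only hydrogen at C2' and C6', so the C8–C1' axis should rotate freely and nothing stereochemical has to be set. The 2-methoxyquinone is a vinylogous ester and a Michael acceptor, open to nucleophiles, bases and reducing metals, so it is best unveiled last. The synthesis is demanding for two reasons: the C8–C1' bond lies peri to the C1 carbonyl, the most crowded position of the naphthalene, and the ring A methoxy group must sit on C2, next to the carbonyl that neighbours C8, and not on C3. The strategy rests on two observations: C2' to C5' of ring C, with both methoxy groups, are the four carbons of diene 10, which leaves C1' and C6' as an ethynyl group on C8; and the oxygen on C1 is the one group placed to direct a metal to the C8–H bond.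

## Retrosynthetic reasoning

**14 to 13.** The C4 carbonyl oxygen is removed first, which leads back to naphthol 13 with ring A as an aromatic 2-methoxy-1-naphthol. The quinone is the most fragile part of 14, so it should appear in the last step. A 1-naphthol whose para position is free is oxidised by a nitroxyl radical oxidant at that position. In 13 the ortho position C2 is occupied and C4 is the only free position para to the hydroxyl, so the oxygen pattern of ring A follows from the substrate. The forward reaction has to touch ring A only; rings B and C carry ethers and no phenol.

**13 to 12.** The O–H bond is exchanged for a methoxymethyl acetal, giving 12. The hydroxyl must be masked throughout the alkyne chemistry and the dehydrogenation. An acetal can later be removed by acid without touching the four methyl ethers.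

**12 to 11.** Ring C is taken back by two hydrogen atoms, at C2' and C5', to the 1,4-cyclohexadiene 11. No skeletal bond changes. The step is needed because an alkyne and a diene combine to a cyclohexadiene and not to an arene. In the forward direction a quinone hydride acceptor should remove the two hydrogens, driven by aromatisation.

**11 to 9 and 10.** This is the key disconnection: C1'–C2' and C5'–C6' are cut. The C2'–C5' fragment with both methoxy groups is diene 10 itself. The diene is symmetric, so only one constitution can result. What remains on the naphthalene is the terminal alkyne 9. Cutting C8–C1' instead would require joining two arenes at the peri position next to an oxygen substituent, the slowest kind of biaryl coupling. A linear two-carbon group at C8 avoids that problem. An unactivated alkyne and an electron-rich diene do not combine thermally, so the forward step needs a low-valent cobalt catalyst to bring them together. It must also engage the alkyne as the only two-carbon partner.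

**9 to 8 to 7.** The C(sp)–H bond is traced to a C(sp)–Si bond and the acetal to the free hydroxyl. The alkyne is stored as its triisopropylsilyl derivative. In the forward direction the order matters: the hydroxyl is capped (7 to 8) before the silyl group is removed (8 to 9), because a free peri hydroxyl next to a terminal alkyne could add across it.

**7 to 5 and 6.** The C8–C(sp) bond is cut. Electrophilic substitution cannot reach C8, but the C1 hydroxyl of 5 lies next to the C8–H bond. With C2 occupied by methoxy, the hydroxyl can guide a metal only to C8. A catalysed C–H alkynylation with bromoalkyne 6 therefore installs the two carbons without any halogenation at C8.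

**5 to 2 to 1.** The C1–O bond is traced to a C1–Br bond and then to C1–H. In 1 the position C1 is alpha and ortho to a methoxy group, the most nucleophilic site, and it is equivalent to C5 by symmetry. Bromination followed by exchange of bromine for oxygen through boron gives 5. The purchasable naphthalene 1 already carries the C2 and C6 methoxy groups in the right places.

## Alternatives that were turned down

**Alternative 1:** Rings A and B are built together by cutting C4a–C8a, C5–C6 and C7–C8. In the forward direction the diyne A1, an aryl ynone joined by three methylene groups to a terminal alkyne, would be cyclotrimerised with the alkynyl boronate A2 under a ruthenium or rhodium catalyst to give the boryl tetralone A3.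
- For it: three C–C bonds and two rings arise in one operation. Ring C enters on an alkyne carbon, so no hindered biaryl coupling is needed. The boron at C6 is a handle for the ring B oxygen. On bond-forming economy and convergence it is stronger than the chosen route.
- Against it: both A1 and A2 are unsymmetrical, so the boron ends on C6 and not C7 only through a steric bias of the catalyst; the structure does not enforce it. The two terminal alkynes can also trimerise with themselves, and the ynone is a Michael acceptor.
- Against it: A3 has ring A as a saturated ketone. The C–B bond must be oxidised and methylated, and C2, C3 and C4 must then be raised in oxidation level and the resulting hydroxyquinone O-methylated. That means four or more further steps, some under strongly basic aerobic conditions, with ambident methylation at the end.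
- In its place the chosen strategy offers regiochemistry fixed by symmetry and by the position of the C1 oxygen, and a ring A that needs one oxidation only.

**Alternative 2:** Ring B is cut at C4a–C5 and C6–C7. The fused pyranone A4 would act as an electron-poor diene towards the ketene acetal A5. Decarboxylative aromatisation with loss of one acetal methoxy group would give the tetralone A6.
- For it: A4 should be reachable in a single condensation from two simple building blocks. The polarity of the two partners places the methoxy group on C6. Ring C is present from the start. This is probably the shortest of the four strategies, and on step count it is stronger than the chosen one.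
- Against it: the reacting diene terminus at the ring fusion, the carbon bound to the lactone oxygen, is fully substituted, and the neighbouring aryl group is twisted and electron-donating. The cycloaddition must therefore build a quaternary bridgehead on a deactivated diene and will need heat. Addition of A5 to the ketone or conjugate addition with ring opening can compete.
- Against it: A6 is again a tetralone, so the full oxidation-level build-up of ring A and the ambident O-methylation remain.
- In its place the chosen strategy offers a key step at room temperature under neutral conditions and a ring A whose C1 and C2 oxygens are present from the first steps.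

**Alternative 3:** Ring A is cut at C3–C4. Base would convert the methyl group of the aryl 1,2-diketone A7 into an enolate that attacks the ortho ester in a Claisen condensation. The product is the hydroxyquinone A8, and one O-methylation would give 14.
- For it: ring A is formed at the right oxidation level with the hydroxyl on C2 beyond doubt. No oxidation is run in the presence of electron-rich arenes. In end-game redox economy it is stronger than the chosen route.
- Against it: A7 is a 1,2,3,5-tetrasubstituted benzene with the diketone between the ester and ring C. Making it requires the hindered biaryl bond ortho to an acyl group, the coupling the chosen route avoids, plus installation of a 1,2-diketone.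
- Against it: the enolisable diketone is exposed to alkoxide, which invites aldol self-condensation, benzilic-type rearrangement and attack at the wrong carbonyl. The final methylation is ambident.
- In its place the chosen strategy offers a precursor reached in five steps from a symmetric naphthalene, with no coupling of two arenes.

Key step: step 6

Assumption: the C8–C1' axis is taken as freely rotating (no ortho substituent on ring C), so 14 is treated as achiral; compounds 1, 6 and 10 are taken as purchasable.

## Route

**Step 1**
Reactants: 1 2,6-dimethoxynaphthalene
Product: 2 1-bromo-2,6-dimethoxynaphthalene
Conditions: NBS (1.0 equiv), MeCN, 0 °C to rt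
Reagents that add atoms: N-bromosuccinimide, O=C1CCC(=O)N1Br
Why: Electrophilic aromatic bromination; C1 is alpha and ortho to the C2 methoxy group, the most nucleophilic site, and C1 and C5 of 1 are equivalent by symmetry, so one equivalent of NBS should give a single monobromide.

**Step 2**
Reactants: 2 1-bromo-2,6-dimethoxynaphthalene
Product: 5 2,6-dimethoxynaphthalen-1-ol, via 1-lithio-2,6-dimethoxynaphthalene 3 (not isolated), via lithium aryltrimethoxyborate 4 (not isolated)
Conditions: n-BuLi, THF, −78 °C; B(OMe)3, −78 °C to rt; then AcOH, aq. H2O2, 0 °C to rt
Reagents that add atoms: hydrogen peroxide, OO
Why: Bromine–lithium exchange, borylation and oxidative 1,2-migration of the aryl group from boron to oxygen (arylboronate oxidation) put the oxygen exactly on C1; the weakly acidic peroxide medium should spare the electron-rich naphthol from base-promoted air oxidation.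

**Step 3**
Reactants: 5 2,6-dimethoxynaphthalen-1-ol; 6 (bromoethynyl)triisopropylsilane
Product: 7 2,6-dimethoxy-8-[(triisopropylsilyl)ethynyl]naphthalen-1-ol
Conditions: [RuCl2(p-cymene)]2 (cat.), K2CO3, ClCH2CH2Cl, 50 °C
Reagents that add atoms: none
Why: Ruthenium-catalysed hydroxyl-directed peri C–H alkynylation of a 1-naphthol with a silyl bromoalkyne: the naphthoxide binds ruthenium, carbonate-assisted metalation at C8 gives a five-membered ruthenacycle, the bromoalkyne inserts and bromide is eliminated. C2 is blocked by methoxy, so C8–H is the only C–H bond within reach of the oxygen, and the bulky silyl group should keep the hydroxyl from adding across the new alkyne.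

**Step 4**
Reactants: 7 2,6-dimethoxy-8-[(triisopropylsilyl)ethynyl]naphthalen-1-ol
Product: 8 2,6-dimethoxy-1-(methoxymethoxy)-8-[(triisopropylsilyl)ethynyl]naphthalene
Conditions: MOMCl, i-Pr2NEt, CH2Cl2, 0 °C to rt
Reagents that add atoms: chloromethyl methyl ether, COCCl
Why: O-alkylation of the naphthol to its methoxymethyl ether (Williamson-type acetal formation); the acidic, nucleophilic peri hydroxyl is capped before the alkyne is unmasked, so it can neither add to the terminal alkyne nor bind the cobalt catalyst later.

**Step 5**
Reactants: 8 2,6-dimethoxy-1-(methoxymethoxy)-8-[(triisopropylsilyl)ethynyl]naphthalene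
Product: 9 8-ethynyl-2,6-dimethoxy-1-(methoxymethoxy)naphthalene
Conditions: Bu4NF, THF, 0 °C to rt
Reagents that add atoms: none
Why: Fluoride-induced protodesilylation of a silyl alkyne; the acetal and the methyl ethers are inert to fluoride.

**Step 6**
Reactants: 9 8-ethynyl-2,6-dimethoxy-1-(methoxymethoxy)naphthalene; 10 2,3-dimethoxybuta-1,3-diene
Product: 11 8-(4,5-dimethoxycyclohexa-1,4-dien-1-yl)-2,6-dimethoxy-1-(methoxymethoxy)naphthalene
Conditions: CoBr2(dppe) (10 mol%), Zn (20 mol%), ZnI2 (20 mol%), 10 (2 equiv), CH2Cl2, rt
Reagents that add atoms: none
Why: Zinc should reduce CoBr2(dppe) to a monovalent cobalt species, which ZnI2 frees of halide so that the terminal alkyne of 9 and the s-cis diene 10 can both bind. Oxidative cyclisation joins one alkyne carbon to one diene terminus in a cobaltacycle and reductive elimination forms the second sigma bond, so that C1'–C2' and C5'–C6' are made and ring C closes as a six-membered carbocycle by an intermolecular [4+2] annulation of the two-carbon alkyne and the four-carbon diene. The closest known reaction type is the cobalt-catalysed neutral Diels–Alder reaction of unactivated terminal alkynes with 1,3-dienes, oxygen-substituted dienes included, which gives 1,4-cyclohexadienes. No stereocentre is formed, and regioselectivity is not at stake, because 10 has a twofold axis and both orientations give the same constitution with the methoxy groups on C3' and C4'. The step needs chemoselectivity for the alkyne: ring A is an aromatic naphthyl ether with no quinone or other dienophilic double bond, the hydroxyl is capped, and the excess of 10 should hold back alkyne cyclotrimerisation. The linear ethynyl group projects away from the peri substituent, so the crowding at C8 is met only after the ring has formed. The bis(enol ether) 11 is acid-labile and should be passed through basic alumina and used at once.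

**Step 7**
Reactants: 11 8-(4,5-dimethoxycyclohexa-1,4-dien-1-yl)-2,6-dimethoxy-1-(methoxymethoxy)naphthalene
Product: 12 8-(3,4-dimethoxyphenyl)-2,6-dimethoxy-1-(methoxymethoxy)naphthalene
Conditions: DDQ (1.1 equiv), toluene, rt
Reagents that add atoms: none
Why: DDQ dehydrogenation of a 1,4-cyclohexadiene (hydride abstraction from a doubly allylic CH2, then proton loss) is driven by aromatisation and should be fast at room temperature, so the bis(enol ether) is consumed before it can hydrolyse; the acetal keeps ring A from being oxidised as a free naphthol.

**Step 8**
Reactants: 12 8-(3,4-dimethoxyphenyl)-2,6-dimethoxy-1-(methoxymethoxy)naphthalene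
Product: 13 8-(3,4-dimethoxyphenyl)-2,6-dimethoxynaphthalen-1-ol
Conditions: HCl (cat.), MeOH, 40 °C
Reagents that add atoms: none
Why: Acid-catalysed acetal exchange (cleavage of the methoxymethyl ether) in methanol, which traps the methoxymethyl cation as its dimethyl acetal and so protects the electron-rich rings from alkylation; aryl methyl ethers are stable under these conditions.

**Step 9**
Reactants: 13 8-(3,4-dimethoxyphenyl)-2,6-dimethoxynaphthalen-1-ol
Product: 14 8-(3,4-dimethoxyphenyl)-2,6-dimethoxynaphthalene-1,4-dione
Conditions: (KSO3)2NO (2.5 equiv), KH2PO4, acetone/H2O, rt
Reagents that add atoms: potassium nitrosodisulfonate (Fremy's salt), [K+].[K+].[O]N(S(=O)(=O)[O-])S(=O)(=O)[O-]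
Why: Teuber oxidation: the nitroxyl radical abstracts the phenolic hydrogen, a second one adds at the free para position C4, and loss of imidodisulfonate gives the 1,4-quinone. C4 is the only unsubstituted position para to the hydroxyl, and rings B and C carry no phenol, so they should stay untouched.

## Compound list

1 | 2,6-dimethoxynaphthalene | COc1ccc2cc(OC)ccc2c1 | starting material
2 | 1-bromo-2,6-dimethoxynaphthalene | Brc1c(OC)ccc2cc(OC)ccc12 | intermediate
3 | 1-lithio-2,6-dimethoxynaphthalene | [Li]c1c(OC)ccc2cc(OC)ccc12 | intermediate
4 | lithium (2,6-dimethoxynaphthalen-1-yl)trimethoxyborate | [Li+].CO[B-](OC)(OC)c1c(OC)ccc2cc(OC)ccc12 | intermediate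
5 | 2,6-dimethoxynaphthalen-1-ol | Oc1c(OC)ccc2cc(OC)ccc12 | intermediate
6 | (bromoethynyl)triisopropylsilane | CC(C)[Si](C#CBr)(C(C)C)C(C)C | starting material
7 | 2,6-dimethoxy-8-[(triisopropylsilyl)ethynyl]naphthalen-1-ol | Oc1c(OC)ccc2cc(OC)cc(C#C[Si](C(C)C)(C(C)C)C(C)C)c12 | intermediate
8 | 2,6-dimethoxy-1-(methoxymethoxy)-8-[(triisopropylsilyl)ethynyl]naphthalene | COCOc1c(OC)ccc2cc(OC)cc(C#C[Si](C(C)C)(C(C)C)C(C)C)c12 | intermediate
9 | 8-ethynyl-2,6-dimethoxy-1-(methoxymethoxy)naphthalene | COCOc1c(OC)ccc2cc(OC)cc(C#C)c12 | intermediate
10 | 2,3-dimethoxybuta-1,3-diene | C=C(OC)C(=C)OC | starting material
11 | 8-(4,5-dimethoxycyclohexa-1,4-dien-1-yl)-2,6-dimethoxy-1-(methoxymethoxy)naphthalene | COCOc1c(OC)ccc2cc(OC)cc(C3=CCC(OC)=C(OC)C3)c12 | intermediate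
12 | 8-(3,4-dimethoxyphenyl)-2,6-dimethoxy-1-(methoxymethoxy)naphthalene | COCOc1c(OC)ccc2cc(OC)cc(-c3ccc(OC)c(OC)c3)c12 | intermediate
13 | 8-(3,4-dimethoxyphenyl)-2,6-dimethoxynaphthalen-1-ol | Oc1c(OC)ccc2cc(OC)cc(-c3ccc(OC)c(OC)c3)c12 | intermediate
14 | 8-(3,4-dimethoxyphenyl)-2,6-dimethoxynaphthalene-1,4-dione | COC1=CC(=O)c2cc(OC)cc(-c3ccc(OC)c(OC)c3)c2C1=O | target

## Step count and least certain steps

Total step count: 9. Longest linear sequence: 9 steps, from 1 to 14; 6 and 10 enter as purchased reagents.

**Step 6 (key step).** Several processes could divert it. The acetal and methoxy oxygens next to C8 may chelate cobalt and slow turnover. ZnI2 or cobalt may activate the alkyne towards attack by the peri ether oxygen, giving cycloisomerisation with loss or shift of the methoxymethyl group. The terminal alkyne may cyclotrimerise faster than it combines with the electron-rich diene. The Lewis acid together with traces of water may hydrolyse the enol ethers of the adduct. The fallback gives up the ring construction and attaches ring C intact. It sets out from naphthol 5: Pd(OAc)2-catalysed hydroxyl-directed peri C–H arylation with 4-iodo-1,2-dimethoxybenzene (Cs2CO3, DMF, 110 °C) should give naphthol 13 directly, and the route is rejoined at 13 for the final oxidation. This is shorter, but it depends on coupling two electron-rich arenes at the peri position at high temperature, with O-arylation and naphtholate oxidation as competitors, which is why it is held in reserve. No compound outside the list is made on this path, so it is entered below as F0.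

**Step 3.** The electron-rich naphtholate may be oxidised under the basic conditions. The C1 oxygen and the C2 methoxy group may bind ruthenium as a chelate and compete with metalation at C8. The product hydroxyl may add to the alkyne. The fallback replaces catalytic C–H alkynylation by stoichiometric metalation and cross-coupling, starting from 5. Directed lithiation of the lithium naphthoxide (t-BuLi, tetrahydropyran, rt to 50 °C), for which C8 is the only position next to the O–Li group once C2 is blocked, is quenched with iodine to give 8-iodo-2,6-dimethoxynaphthalen-1-ol F1 after aqueous work-up. The uncertainty of this lithiation is competing metalation ortho to a methoxy group. Protection of F1 with MOMCl and i-Pr2NEt gives 8-iodo-2,6-dimethoxy-1-(methoxymethoxy)naphthalene F2 as the coupling partner. Sonogashira coupling of F2 with ethynyltriisopropylsilane (PdCl2(PPh3)2, CuI, Et3N, 60 °C) then gives 8, where the route is rejoined.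

**Step 9.** The second nitroxyl radical may add at C2, ipso to the methoxy group, and loss of the methoxy group would lead to an ortho-quinone. Naphthoxyl radicals may also couple with each other. The fallback fixes the para position by a polar substitution, starting from 13. Azo coupling with diazotised 4-aminobenzenesulfonic acid (aq. NaOH, 0 °C) should occur at C4, the only free position ortho or para to the hydroxyl, to give 4-{(E)-[5-(3,4-dimethoxyphenyl)-4-hydroxy-3,7-dimethoxynaphthalen-1-yl]diazenyl}benzenesulfonic acid F3 as the azo dye. Reduction of F3 with Na2S2O4 cleaves the azo group to 4-amino-8-(3,4-dimethoxyphenyl)-2,6-dimethoxynaphthalen-1-ol F4 and the sulfonated aniline. Oxidation of F4 with FeCl3 in dilute aqueous HCl, followed by hydrolysis of the quinone imine, gives 14.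

**Step 2.** Peroxide or air may oxidise the electron-rich naphthol further, and the aryllithium may be protonated back to 1. The fallback forms the C–O bond without any oxidant, starting from 2: palladium-catalysed hydroxylation of the aryl bromide (Pd2(dba)3, 2-di-tert-butylphosphino-2',4',6'-triisopropylbiphenyl, KOH, dioxane/H2O, 100 °C, under argon) should give 5 directly, where the route is rejoined. No compound outside the list is made on this path, so it is entered below as F0.

## Further compounds

F0 | step 6 | none | none
F1 | step 3 | 8-iodo-2,6-dimethoxynaphthalen-1-ol | Oc1c(OC)ccc2cc(OC)cc(I)c12
F2 | step 3 | 8-iodo-2,6-dimethoxy-1-(methoxymethoxy)naphthalene | COCOc1c(OC)ccc2cc(OC)cc(I)c12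
F3 | step 9 | 4-{(E)-[5-(3,4-dimethoxyphenyl)-4-hydroxy-3,7-dimethoxynaphthalen-1-yl]diazenyl}benzenesulfonic acid | COc1cc(/N=N/c2ccc(cc2)S(=O)(=O)O)c2cc(OC)cc(-c3ccc(OC)c(OC)c3)c2c1O
F4 | step 9 | 4-amino-8-(3,4-dimethoxyphenyl)-2,6-dimethoxynaphthalen-1-ol | COc1cc(N)c2cc(OC)cc(-c3ccc(OC)c(OC)c3)c2c1O
F0 | step 2 | none | none
A1 | alternative 1 | 1-(3,4-dimethoxyphenyl)octa-1,7-diyn-3-one | COc1ccc(cc1OC)C#CC(=O)CCCC#C
A2 | alternative 1 | 2-ethynyl-4,4,5,5-tetramethyl-1,3,2-dioxaborolane | CC1(C)OB(OC1(C)C)C#C
A3 | alternative 1 | 8-(3,4-dimethoxyphenyl)-6-(4,4,5,5-tetramethyl-1,3,2-dioxaborolan-2-yl)-3,4-dihydronaphthalen-1(2H)-one | CC1(C)OB(OC1(C)C)c1cc2CCCC(=O)c2c(c1)-c1ccc(OC)c(OC)c1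
A4 | alternative 2 | 4-(3,4-dimethoxyphenyl)-7,8-dihydro-2H-chromene-2,5(6H)-dione | COc1ccc(cc1OC)C1=CC(=O)OC2=C1C(=O)CCC2
A5 | alternative 2 | 1,1-dimethoxyethene | C=C(OC)OC
A6 | alternative 2 | 8-(3,4-dimethoxyphenyl)-6-methoxy-3,4-dihydronaphthalen-1(2H)-one | COc1cc2CCCC(=O)c2c(c1)-c1ccc(OC)c(OC)c1
A7 | alternative 3 | methyl 3-(3,4-dimethoxyphenyl)-5-methoxy-2-(2-oxopropanoyl)benzoate | COC(=O)c1cc(OC)cc(-c2ccc(OC)c(OC)c2)c1C(=O)C(C)=O
A8 | alternative 3 | 8-(3,4-dimethoxyphenyl)-2-hydroxy-6-methoxynaphthalene-1,4-dione | O=C1C=C(O)C(=O)c2c1cc(OC)cc2-c1ccc(OC)c(OC)c1
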